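**Retrosynthetic overview** (ring A = the methoxy-bearing quinone, ring B = the dihydroxyquinone)
1. Ring B is not built but bought as 2,5-dihydroxy-1,4-benzoquinone: the last disconnection is the bond between the linker and the ring B carbon, made by proline/Hantzsch-ester reductive alkylation of 2,5-dihydroxy-3-methyl-1,4-benzoquinone with a ring A aldehyde.
2. Ring A is traced back to a mirror-symmetric 2-alkyl-4,6-dimethoxy-5-methylresorcinol. The mirror plane through the C-methyl and the chain-bearing carbons makes both para hydroxy/methoxy pairs equivalent, so oxidative demethylation places the methyl ether without any selective step.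
3. That arene is cut at two ring bonds, C(CH3)–C(OCH3) and C(OH)–C(chain), into two three-carbon α-dicarbonyl units joined head to tail: chain–CH2–CO–CH(OMe)2 and CH3CH2–C(OMe)2–CO2Me. One flask joins them by Claisen acylation, then acetal/enol ether ring closure and aromatization.
4. Enabling feature: ring A is a six-membered ring with oxygen on four carbons (1,2,4,5) and a carbon substituent on the other two, i.e. twice the triad C(alkyl)–C(O)–C(O), formally two 2-oxo acid units condensed head to tail. The two oxygens flanking the C-methyl carbon sit on the former acetal carbon and the former ketal carbon and arrive already methylated.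
5. Ring order: only ring A is formed (step 4). The linker is made before it (steps 1–2), quinone and aldehyde are unveiled after it (steps 5–6), and ring B is attached last (step 8).

Key step: step 4

Remark: the target is drawn as one tautomer of each hydroxyquinone; since 2-hydroxy-1,4-quinone tautomers interconvert, placing the methoxy group on an oxygen next to the C-methyl carbon of ring A defines the structure. The target has no stereocentre.

**Step 1**
Reactants: 1 11-bromoundec-1-ene; 2 1,4-dibromobutane
Product: 4 15-bromopentadec-1-ene, via undec-10-en-1-ylmagnesium bromide 3 (not isolated)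
Conditions: Mg, THF, reflux; then 2 (4 equiv), Li2CuCl4 (3 mol %), THF, −10 °C → rt
Reagents that add atoms: none
Why: Copper-catalysed sp3–sp3 Grignard cross-coupling (Kochi type) of a primary alkylmagnesium bromide with a primary alkyl bromide, kept at mono-coupling by the excess of the cheap, distillable dibromide 2.

**Step 2**
Reactants: 4 15-bromopentadec-1-ene; 5 methyl 2,2-dimethoxyacetate
Product: 7 1,1-dimethoxyheptadec-16-en-2-one, via pentadec-14-en-1-ylmagnesium bromide 6 (not isolated)
Conditions: Mg, THF, 45 °C; then added to 5 (2 equiv), THF, −78 °C; aq. NH4Cl
Reagents that add atoms: none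
Why: Grignard acylation with an α,α-dialkoxy ester: the magnesium-chelated tetrahedral adduct should persist at −78 °C and release the ketone only on quenching, so that a second addition is avoided.

**Step 3**
Reactants: 8 methyl 2-oxobutanoate
Product: 9 methyl 2,2-dimethoxybutanoate
Conditions: HC(OMe)3 (3 equiv), MeOH, H2SO4 (cat.), reflux
Reagents that add atoms: trimethyl orthoformate, COC(OC)OC
Why: Acid-catalysed ketalization of the ketone carbonyl of an α-keto ester, driven by the orthoformate as water scavenger; the product has neither an α-hydrogen nor a free ketone, which makes it a clean Claisen acceptor.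

**Step 4**
Reactants: 7 1,1-dimethoxyheptadec-16-en-2-one; 9 methyl 2,2-dimethoxybutanoate
Product: 12 4,6-dimethoxy-5-methyl-2-(tetradec-13-en-1-yl)benzene-1,3-diol, via tetramethoxy diketone 10 (not isolated), via bis(trimethylsilyl) ether 11 (not isolated)
Conditions: LiN(SiMe3)2 (2.2 equiv), toluene, −78 °C; 9 (1.5 equiv), −78 °C → rt; then CH2Cl2, i-Pr2NEt (4 equiv), Me3SiOTf (7 equiv), −78 °C → rt; then 1 M HCl, THF, rt
Reagents that add atoms: none
Why: Proposed new method: LiN(SiMe3)2 should deprotonate 7 at the chain-side methylene (the acetal methine is the poorer kinetic acid and acylation there could not be driven by enolate formation), and this enolate should be acylated by 9, an ester without α-hydrogen or free ketone, in a crossed Claisen condensation that forms the bond between the chain-bearing carbon and the future hydroxyl-bearing carbon and stops at the enolate of 10. Me3SiOTf/i-Pr2NEt should then convert the ketal, the only masked carbonyl with β-hydrogens, into its methyl enol ether and ionize the acetal, which has none, to an oxocarbenium ion, whose capture by the enol ether carbon forms the bond between the methyl-bearing and the methoxy-bearing carbon and closes the six-membered ring in a 6-(enolendo)-exo-trig mode (a 6π-electrocyclization of the fully enolized trienol ether followed by loss of methanol would lead to the same ring). Proton loss restores the enol ether, and silyl enolization of the one remaining ring C–H aromatizes the ring to 11, in which both oxygens next to the C-methyl carbon are still methyl ethers and both oxygens next to the chain are silyl ethers that the acidic work-up frees. The closest known reaction types are the Claisen acylation of ketone enolates with α,α-dialkoxy esters and the Me3SiOTf-mediated enol ether formation/Mukaiyama-type addition to acetals, which have not been merged into a benzannulation of this kind. The two sp3 ring carbons formed in the closure are transient and are erased on aromatization, so no stereocentre has to be controlled. The selectivities needed are head-to-tail regiochemistry and retention of exactly one methoxy group on each masked carbonyl carbon; the first is secured because only the ketal can become a nucleophile and only the acetal an electrophile, the second because the anhydrous, amine-buffered medium lets aromatization outrun β-elimination of methanol.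

**Step 5**
Reactants: 12 4,6-dimethoxy-5-methyl-2-(tetradec-13-en-1-yl)benzene-1,3-diol
Product: 13 2-hydroxy-5-methoxy-6-methyl-3-(tetradec-13-en-1-yl)cyclohexa-2,5-diene-1,4-dione
Conditions: PhI(OAc)2 (1.1 equiv), MeCN/H2O 2:1, 0 °C
Reagents that add atoms: water, O
Why: Oxidative demethylation of a p-methoxyphenol by trivalent iodine (attack of water at the methoxy-bearing para carbon, loss of methanol): because 12 has a mirror plane through the C-methyl and the chain-bearing carbons, either para hydroxy/methoxy pair (or an ortho pair, after tautomerization of the hydroxy-o-quinone) should give the same quinone, with methoxy next to the C-methyl carbon and hydroxyl next to the chain, while the isolated alkene is inert.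

**Step 6**
Reactants: 13 2-hydroxy-5-methoxy-6-methyl-3-(tetradec-13-en-1-yl)cyclohexa-2,5-diene-1,4-dione
Product: 14 13-(2-hydroxy-5-methoxy-4-methyl-3,6-dioxocyclohexa-1,4-dien-1-yl)tridecanal
Conditions: O3 (1 equiv), CH2Cl2/MeOH, −78 °C; then Me2S, −78 °C → rt
Reagents that add atoms: ozone, [O-][O+]=O
Why: Ozonolysis with reductive work-up: the monosubstituted alkene is far more electron-rich than the two acceptor-conjugated, fully substituted ring double bonds, so that one equivalent of ozone should cleave it selectively to the aldehyde.

**Step 7**
Reactants: 15 2,5-dihydroxycyclohexa-2,5-diene-1,4-dione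
Product: 16 2,5-dihydroxy-3-methylcyclohexa-2,5-diene-1,4-dione
Conditions: CH2O (37 % aq., 1 equiv, slow addition), 15 (2 equiv), Hantzsch ester (1.1 equiv), L-proline (20 mol %), CH2Cl2/EtOH, rt
Reagents that add atoms: formaldehyde, C=O
Why: Three-component reductive alkylation: proline-mediated Knoevenagel condensation of the vinylogous acid with formaldehyde gives an o-quinone methide that is reduced in situ by hydride transfer from the Hantzsch ester; the excess of 15 and slow addition of formaldehyde should hold the reaction at mono-methylation.

**Step 8**
Reactants: 14 13-(2-hydroxy-5-methoxy-4-methyl-3,6-dioxocyclohexa-1,4-dien-1-yl)tridecanal; 16 2,5-dihydroxy-3-methylcyclohexa-2,5-diene-1,4-dione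
Product: 17 2,5-dihydroxy-3-[13-(2-hydroxy-5-methoxy-4-methyl-3,6-dioxocyclohexa-1,4-dien-1-yl)tridecyl]-6-methylcyclohexa-2,5-diene-1,4-dione (target CNP0107579.0)
Conditions: 16 (1.2 equiv), Hantzsch ester (1.2 equiv), L-proline (20 mol %), CH2Cl2, rt; air on work-up
Reagents that add atoms: none
Why: The same Knoevenagel condensation/hydride transfer (three-component reductive alkylation) at the only nucleophilic ring C–H present, the free position of 16, forms the last linker–ring bond; ring A is fully substituted and cannot condense, and any hydroquinone formed by adventitious hydride transfer is reoxidized by air on work-up.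

**Compound list**
1 | 11-bromoundec-1-ene | C=CCCCCCCCCCBr | starting material
2 | 1,4-dibromobutane | BrCCCCBr | starting material
3 | undec-10-en-1-ylmagnesium bromide | C=CCCCCCCCCC[Mg]Br | intermediate
4 | 15-bromopentadec-1-ene | C=CCCCCCCCCCCCCCBr | intermediate
5 | methyl 2,2-dimethoxyacetate | COC(OC)C(=O)OC | starting material
6 | pentadec-14-en-1-ylmagnesium bromide | C=CCCCCCCCCCCCCC[Mg]Br | intermediate
7 | 1,1-dimethoxyheptadec-16-en-2-one | COC(OC)C(=O)CCCCCCCCCCCCCC=C | intermediate
8 | methyl 2-oxobutanoate | CCC(=O)C(=O)OC | starting material
9 | methyl 2,2-dimethoxybutanoate | CCC(OC)(OC)C(=O)OC | intermediate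
10 | 1,1,5,5-tetramethoxy-3-(tetradec-13-en-1-yl)heptane-2,4-dione (present as its lithium enolate) | CCC(OC)(OC)C(=O)C(CCCCCCCCCCCCC=C)C(=O)C(OC)OC | intermediate
11 | [4,6-dimethoxy-5-methyl-2-(tetradec-13-en-1-yl)-1,3-phenylene]bis(oxy)bis(trimethylsilane) | COc1c(C)c(OC)c(O[Si](C)(C)C)c(CCCCCCCCCCCCC=C)c1O[Si](C)(C)C | intermediate
12 | 4,6-dimethoxy-5-methyl-2-(tetradec-13-en-1-yl)benzene-1,3-diol | COc1c(C)c(OC)c(O)c(CCCCCCCCCCCCC=C)c1O | intermediate
13 | 2-hydroxy-5-methoxy-6-methyl-3-(tetradec-13-en-1-yl)cyclohexa-2,5-diene-1,4-dione | COC1=C(C)C(=O)C(O)=C(CCCCCCCCCCCCC=C)C1=O | intermediate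
14 | 13-(2-hydroxy-5-methoxy-4-methyl-3,6-dioxocyclohexa-1,4-dien-1-yl)tridecanal | COC1=C(C)C(=O)C(O)=C(CCCCCCCCCCCCC=O)C1=O | intermediate
15 | 2,5-dihydroxycyclohexa-2,5-diene-1,4-dione | O=C1C=C(O)C(=O)C=C1O | starting material
16 | 2,5-dihydroxy-3-methylcyclohexa-2,5-diene-1,4-dione | CC1=C(O)C(=O)C=C(O)C1=O | intermediate
17 | 2,5-dihydroxy-3-[13-(2-hydroxy-5-methoxy-4-methyl-3,6-dioxocyclohexa-1,4-dien-1-yl)tridecyl]-6-methylcyclohexa-2,5-diene-1,4-dione | COC1=C(C)C(=O)C(O)=C(CCCCCCCCCCCCCC2=C(O)C(=O)C(C)=C(O)C2=O)C1=O | target

Total step count: 8. Longest linear sequence: 6 steps (steps 1, 2, 4, 5, 6, 8).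

**Steps most likely to fail**

Step 4 (Proposed new method). What may go wrong: incomplete C-acylation of the enolate by the hindered quaternary ester; sluggish ionization of an acetal that sits next to a carbonyl group; O- instead of C-attack on the oxocarbenium ion; loss of the acetal methoxy group by β-elimination before aromatization. Fallback with known chemistry, setting out from 1 (through its Grignard reagent 3) and 15 and rejoining the route at 13: 3 is opened onto oxetane (CuI cat., THF) to give tetradec-13-en-1-ol F1, and Swern oxidation gives tetradec-13-enal F2. Reductive alkylation of 15 with F2 (L-proline, Hantzsch ester) should give 2,5-dihydroxy-3-(tetradec-13-en-1-yl)cyclohexa-2,5-diene-1,4-dione F3. Acid-catalysed methanolysis (MeOH, H2SO4) should etherify the less hindered vinylogous acid position, the one next to the ring C–H, to give 2-hydroxy-5-methoxy-3-(tetradec-13-en-1-yl)cyclohexa-2,5-diene-1,4-dione F4. Minisci-type radical methylation of the last ring C–H (MeB(OH)2, AgNO3 cat., K2S2O8) should then give 13.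

Step 6. What may go wrong: competing attack of ozone on the donor-substituted double bonds of the quinone, and over-oxidation of the aldehyde. Fallback, setting out from 12 and rejoining at 14 (step 5 is then skipped): Upjohn dihydroxylation of the alkene at the arene stage (OsO4 cat., N-methylmorpholine N-oxide, acetone/H2O) should give racemic 2-(13,14-dihydroxytetradecyl)-4,6-dimethoxy-5-methylbenzene-1,3-diol F5. PhI(OAc)2 (2.2 equiv, MeCN/H2O) should then cleave the glycol and oxidize the ring to the quinone in one operation, so that no ozone ever meets the quinone.

Step 8. What may go wrong: slow condensation at the hindered free position of 16, which lets enamine self-condensation of the aldehyde and hydride transfer to the ring A quinone compete. Fallback, setting out from 14 and 15 and rejoining at 17 (it also bypasses step 7): reductive alkylation of the unhindered 15 with 14 (L-proline, Hantzsch ester) should give 2,5-dihydroxy-3-[13-(2-hydroxy-5-methoxy-4-methyl-3,6-dioxocyclohexa-1,4-dien-1-yl)tridecyl]cyclohexa-2,5-diene-1,4-dione F6. The one remaining ring C–H of ring B is then methylated by Minisci-type radical methylation (MeB(OH)2, AgNO3 cat., K2S2O8) to give 17.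

**Further compounds**
F1 | step 4 | tetradec-13-en-1-ol | C=CCCCCCCCCCCCCO
F2 | step 4 | tetradec-13-enal | C=CCCCCCCCCCCCC=O
F3 | step 4 | 2,5-dihydroxy-3-(tetradec-13-en-1-yl)cyclohexa-2,5-diene-1,4-dione | O=C1C=C(O)C(=O)C(CCCCCCCCCCCCC=C)=C1O
F4 | step 4 | 2-hydroxy-5-methoxy-3-(tetradec-13-en-1-yl)cyclohexa-2,5-diene-1,4-dione | COC1=CC(=O)C(O)=C(CCCCCCCCCCCCC=C)C1=O
F5 | step 6 | 2-(13,14-dihydroxytetradecyl)-4,6-dimethoxy-5-methylbenzene-1,3-diol (racemic) | COc1c(C)c(OC)c(O)c(CCCCCCCCCCCCC(O)CO)c1O
F6 | step 8 | 2,5-dihydroxy-3-[13-(2-hydroxy-5-methoxy-4-methyl-3,6-dioxocyclohexa-1,4-dien-1-yl)tridecyl]cyclohexa-2,5-diene-1,4-dione | COC1=C(C)C(=O)C(O)=C(CCCCCCCCCCCCCC2=C(O)C(=O)C=C(O)C2=O)C1=O
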